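**Plan**

- Retrosynthesis first cuts the O7–Si bond of a late silyl ether, then the C2–C3 bond of the pyranone ring, which opens ring C to an aryl diazomethyl ketone bearing an ortho 3,4-dimethoxybenzyl (veratryl) ether.
- Further cuts remove the diazo nitrogen (back to the acetyl CH3), the O1–CH2 ether bond, the O7 silyl group and the two aryl–prenyl C–C bonds, ending at 2,4-dihydroxyacetophenone.
- Forward: ring A is bought and prenylated at both free positions, O7 is silylated, ring B arrives as the veratryl ether on O1, the acetyl group becomes the diazoketone, and ring C is closed last.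
- Enabling feature: C2 is a methine bonded to O1 and to C1' of the 3,4-dimethoxyphenyl ring B, so it is one C–H of a veratryl ether CH2 lying six atoms from C3 and activated on both sides for carbenoid insertion.
- Stereochemistry: the only stereocentre, C2 (S), is set in the ring closure by a chiral dirhodium(II) prolinate that selects one of the two enantiotopic benzylic hydrogens; the final desilylation is buffered so that C2 is not opened.

Key step: step 5

The enantiomer of the prolinate catalyst Rh2(BSP)4 is chosen to deliver the 2S configuration on this substrate; the sense is checked in the first run.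

**Route**

Step 1
Reactants: 1 2,4-dihydroxyacetophenone; 2 prenyl bromide (1-bromo-3-methylbut-2-ene)
Product: 3 1-[2,4-dihydroxy-3,5-bis(3-methylbut-2-en-1-yl)phenyl]ethan-1-one
Conditions: 2 (2.3 equiv), 10% aq. KOH, 0 °C to rt
Reagents that add atoms: none
Why: Nuclear prenylation by C-alkylation of the ambident phenoxide, which water steers towards carbon by solvating the oxygens, should place the two prenyl groups on C3 and C5, the only ring carbons activated by both phenoxide oxygens.

Step 2
Reactants: 3 1-[2,4-dihydroxy-3,5-bis(3-methylbut-2-en-1-yl)phenyl]ethan-1-one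
Product: 4 1-[2-hydroxy-3,5-bis(3-methylbut-2-en-1-yl)-4-(triisopropylsilyloxy)phenyl]ethan-1-one
Conditions: TIPSOTf (1.05 equiv), 2,6-lutidine, CH2Cl2, −78 to 0 °C
Reagents that add atoms: triisopropylsilyl trifluoromethanesulfonate, CC(C)[Si](OS(=O)(=O)C(F)(F)F)(C(C)C)C(C)C
Why: Chemoselective O-silylation should occur at the free, more acidic 4-OH because the 2-OH is held in a hydrogen bond to the acetyl carbonyl, and the silyl triflate is reactive enough for a phenol flanked by two prenyl groups.

Step 3
Reactants: 4 1-[2-hydroxy-3,5-bis(3-methylbut-2-en-1-yl)-4-(triisopropylsilyloxy)phenyl]ethan-1-one; 5 3,4-dimethoxybenzyl alcohol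
Product: 6 1-[2-[(3,4-dimethoxybenzyl)oxy]-3,5-bis(3-methylbut-2-en-1-yl)-4-(triisopropylsilyloxy)phenyl]ethan-1-one
Conditions: PPh3, DIAD, THF, 0 °C to rt
Reagents that add atoms: none
Why: Mitsunobu etherification joins the one remaining phenol to the unhindered primary benzylic alkoxyphosphonium ion under neutral conditions, which spare the base-labile para-acyl aryl silyl ether and the prenyl groups.

Step 4
Reactants: 6 1-[2-[(3,4-dimethoxybenzyl)oxy]-3,5-bis(3-methylbut-2-en-1-yl)-4-(triisopropylsilyloxy)phenyl]ethan-1-one
Product: 8 2-diazo-1-[2-[(3,4-dimethoxybenzyl)oxy]-3,5-bis(3-methylbut-2-en-1-yl)-4-(triisopropylsilyloxy)phenyl]ethan-1-one, via trifluoroacetyl diketone 7 (not isolated)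
Conditions: LiHMDS, THF, −78 °C, then CF3CO2CH2CF3; 1 M HCl work-up; p-ABSA, Et3N, H2O, MeCN, rt
Reagents that add atoms: 4-acetamidobenzenesulfonyl azide (p-ABSA), CC(=O)Nc1ccc(cc1)S(=O)(=O)N=[N+]=[N-]
Why: In this detrifluoroacetylative (Regitz-type deacylative) diazo transfer, Claisen trifluoroacetylation of the lithium enolate of the methyl ketone activates the CH3 carbon, which then takes the diazo group from the sulfonyl azide while the CF3CO group leaves on the sulfonamide nitrogen.

Step 5
Reactants: 8 2-diazo-1-[2-[(3,4-dimethoxybenzyl)oxy]-3,5-bis(3-methylbut-2-en-1-yl)-4-(triisopropylsilyloxy)phenyl]ethan-1-one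
Product: 9 (2S)-2-(3,4-dimethoxyphenyl)-6,8-bis(3-methylbut-2-en-1-yl)-7-(triisopropylsilyloxy)chroman-4-one
Conditions: Rh2(BSP)4 (1–2 mol %, using the enantiomer that gives 2S), CH2Cl2, rt, slow addition of 8 at high dilution
Reagents that add atoms: none
Why: Rhodium(II) expels N2 from the diazoketone to give an electrophilic acyl carbenoid at the future C3, which inserts through a concerted, asynchronous three-centre (hydride-transfer-like) transition state into a benzylic C–H of the ortho veratryl ether and so makes the C2–C3 bond. The closest known reaction type is the rhodium(II) N-arylsulfonylprolinate-catalysed intramolecular C–H insertion of ortho-alkoxyaryl α-diazoketones into the ether α-C–H bond, which gives 2-substituted chroman-4-ones. The pyranone ring closes as a six-membered ring by formal 1,6-insertion (carbenoid carbon, C4, C4a, C8a, O1, C2), the usual 1,5-site being the ether oxygen itself. C2 is the only new stereocentre and is set by catalyst control, the chiral prolinate ligands around the Rh–Rh core letting only one of the two enantiotopic benzylic hydrogens reach the carbenoid, while the neutral medium offers no retro-oxa-Michael path to scramble it. The step needs insertion to outrun oxonium ylide formation with 1,2-shift of the veratryl group, cyclopropanation and carbene dimerisation; the substrate helps because the C–H is activated by both the O1 lone pair and the electron-rich aryl ring, O1 is a weak donor (a vinylogous ester oxygen crowded by its two ortho neighbours), both prenyl alkenes could be reached only through impossible meta-bridged rings, and slow addition at high dilution suppresses bimolecular paths.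

Step 6
Reactants: 9 (2S)-2-(3,4-dimethoxyphenyl)-6,8-bis(3-methylbut-2-en-1-yl)-7-(triisopropylsilyloxy)chroman-4-one
Product: 10 (2S)-7-hydroxy-2-(3,4-dimethoxyphenyl)-6,8-bis(3-methylbut-2-en-1-yl)chroman-4-one (IN0946)
Conditions: TBAF, AcOH (1:1), THF, 0 °C
Reagents that add atoms: none
Why: Fluoride-driven desilylation of the aryl silyl ether, buffered with acetic acid so that no free phenoxide or enolate can start an E1cB ring opening, should free the 7-OH without touching C2 or cyclising the phenol onto a neighbouring prenyl group.

**Compound list**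

1 | 2,4-dihydroxyacetophenone | CC(=O)c1ccc(O)cc1O | starting material
2 | prenyl bromide (1-bromo-3-methylbut-2-ene) | CC(C)=CCBr | starting material
3 | 1-[2,4-dihydroxy-3,5-bis(3-methylbut-2-en-1-yl)phenyl]ethan-1-one | CC(=O)c1cc(CC=C(C)C)c(O)c(CC=C(C)C)c1O | intermediate
4 | 1-[2-hydroxy-3,5-bis(3-methylbut-2-en-1-yl)-4-(triisopropylsilyloxy)phenyl]ethan-1-one | CC(=O)c1cc(CC=C(C)C)c(O[Si](C(C)C)(C(C)C)C(C)C)c(CC=C(C)C)c1O | intermediate
5 | 3,4-dimethoxybenzyl alcohol | COc1ccc(CO)cc1OC | starting material
6 | 1-[2-[(3,4-dimethoxybenzyl)oxy]-3,5-bis(3-methylbut-2-en-1-yl)-4-(triisopropylsilyloxy)phenyl]ethan-1-one | COc1ccc(COc2c(CC=C(C)C)c(O[Si](C(C)C)(C(C)C)C(C)C)c(CC=C(C)C)cc2C(C)=O)cc1OC | intermediate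
7 | 1-[2-[(3,4-dimethoxybenzyl)oxy]-3,5-bis(3-methylbut-2-en-1-yl)-4-(triisopropylsilyloxy)phenyl]-4,4,4-trifluorobutane-1,3-dione | COc1ccc(COc2c(CC=C(C)C)c(O[Si](C(C)C)(C(C)C)C(C)C)c(CC=C(C)C)cc2C(=O)CC(=O)C(F)(F)F)cc1OC | intermediate
8 | 2-diazo-1-[2-[(3,4-dimethoxybenzyl)oxy]-3,5-bis(3-methylbut-2-en-1-yl)-4-(triisopropylsilyloxy)phenyl]ethan-1-one | COc1ccc(COc2c(CC=C(C)C)c(O[Si](C(C)C)(C(C)C)C(C)C)c(CC=C(C)C)cc2C(=O)C=[N+]=[N-])cc1OC | intermediate
9 | (2S)-2-(3,4-dimethoxyphenyl)-6,8-bis(3-methylbut-2-en-1-yl)-7-(triisopropylsilyloxy)chroman-4-one | COc1ccc([C@@H]2CC(=O)c3cc(CC=C(C)C)c(O[Si](C(C)C)(C(C)C)C(C)C)c(CC=C(C)C)c3O2)cc1OC | intermediate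
10 | (2S)-7-hydroxy-2-(3,4-dimethoxyphenyl)-6,8-bis(3-methylbut-2-en-1-yl)chroman-4-one (IN0946) | COc1ccc([C@@H]2CC(=O)c3cc(CC=C(C)C)c(O)c(CC=C(C)C)c3O2)cc1OC | target

**Count and risks**

Total step count: 6. Longest linear sequence: 6 steps (1 → 3 → 4 → 6 → 8 → 9 → 10).

Steps most likely to fail:

1. Step 5. The carbenoid may be intercepted by the O1 lone pair, giving an oxonium ylide whose 1,2-veratryl shift contracts the ring to a benzofuranone. Discrimination between the two benzylic hydrogens by an acceptor-only carbenoid may also be incomplete, and traces of acid can strip the veratryl group from 8 before the catalyst acts (8 should be handled on base-washed silica). If only the enantiomeric purity falls short, recrystallisation of 10 is foreseen. The fallback gives up the carbenoid and adds ring B to a preformed pyranone. Setting out from 4, condensation with DMF dimethyl acetal (toluene, 90 °C) should give the enaminone (E)-3-(dimethylamino)-1-[2-hydroxy-3,5-bis(3-methylbut-2-en-1-yl)-4-(triisopropylsilyloxy)phenyl]prop-2-en-1-one F1. Brief exposure to dilute HCl in CH2Cl2 should close it to 6,8-bis(3-methylbut-2-en-1-yl)-7-(triisopropylsilyloxy)-4H-chromen-4-one F2. Asymmetric conjugate addition of 3,4-dimethoxyphenylboronic acid (Hayashi–Miyaura type; Pd(OCOCF3)2, the t-Bu-pyridine-oxazoline enantiomer that leads to 2S, NH4PF6, H2O, 1,2-dichloroethane, 60 °C) should then place the aryl group on C2 and return to the route at 9.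

2. Step 1. Alkylation may stop after one prenyl group, or run on to O-alkylation and geminal C-dialkylation with loss of aromaticity, so that the share of clean 3,5-dialkylation is small. The fallback fixes both positions by halogenation and forms the C–C bonds by cross-coupling. Setting out from 1, iodination with I2/HIO3 in aqueous ethanol should give 1-(2,4-dihydroxy-3,5-diiodophenyl)ethan-1-one F3. A twofold Stille coupling with tributyl(3-methylbut-2-en-1-yl)stannane (Pd(PPh3)4, DMF, 90 °C), which transfers the allyl group mainly at its less substituted terminus, should then return to the route at 3.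

3. Step 3. The phenol is hydrogen-bonded to the acetyl group and flanked on both sides, so the activated alcohol may be consumed by alkylation of the hydrazide faster than by the phenoxide. The fallback is a Williamson ether synthesis with a preformed benzylic halide. Setting out from 5, PBr3 in Et2O at 0 °C should give 4-(bromomethyl)-1,2-dimethoxybenzene F4. Used at once, it should alkylate 4 with K2CO3 and catalytic Bu4NI in acetone at reflux, rejoining the route at 6.

**Further compounds**

F1 | step 5 | (E)-3-(dimethylamino)-1-[2-hydroxy-3,5-bis(3-methylbut-2-en-1-yl)-4-(triisopropylsilyloxy)phenyl]prop-2-en-1-one | CN(C)/C=C/C(=O)c1cc(CC=C(C)C)c(O[Si](C(C)C)(C(C)C)C(C)C)c(CC=C(C)C)c1O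
F2 | step 5 | 6,8-bis(3-methylbut-2-en-1-yl)-7-(triisopropylsilyloxy)-4H-chromen-4-one | O=c1ccoc2c(CC=C(C)C)c(O[Si](C(C)C)(C(C)C)C(C)C)c(CC=C(C)C)cc12
F3 | step 1 | 1-(2,4-dihydroxy-3,5-diiodophenyl)ethan-1-one | CC(=O)c1cc(I)c(O)c(I)c1O
F4 | step 3 | 4-(bromomethyl)-1,2-dimethoxybenzene | COc1ccc(CBr)cc1OC
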